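The flask poses 3 questions, all about the product at 30 s.

    starting material + catalyst → catalyst + product (k1 = 0.41 M⁻¹ s⁻¹)
    solid substrate ⇌ starting material, rate k2*(cs2 - [starting material]) while solid is left; crystals form when [starting material] > cs2 (cs2 = 0.20 M, k2 = 0.021 s⁻¹)

solid substrate 0.59 M; catalyst 15 mol%; time 30 s

* amount of product at 30 s, in percent of the solid substrate charged
* the change that raises the amount of product at 30 s, in percent of the solid substrate charged most ("none" if none brings more than 2 percentage points) (autumn / midnight / noon / none)
* amount of product at 30 s, in percent of the solid substrate charged, after autumn

- solid substrate is a solid; its amount is given per volume of the solution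
- at the start none of the solid substrate is in solution
- run time (flask): 30 s

Let a be the dissolved starting material and p the product, both as fractions of the solid charged. The catalyst, charged in the smaller amount at 15 mol%, leaves step 1 as it entered. Its concentration therefore stays as charged, and step 1 is pseudo-first-order in a:

κ = 0.0363 s⁻¹

Saturation lies at σ = 33.9 % of the charge. Dissolving delivers at most 21.4 % by 30 s, less than the charge, so solid remains up to that time and, with kd the dissolution coefficient 0.021 s⁻¹:

da/dt = kd(σ − a) − κa, dp/dt = κa

τ = 1/(kd + κ) = 17.5 s

I carry this settling time τ, the time on which the dissolved fraction climbs to its plateau: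

a = a∞(1 − e^(−t/τ)), a∞ = kd·τ·σ = 12.4 %

p = κ·a∞·[t − τ(1 − e^(−t/τ))] = 7.07 % at 30 s

The plateau lies below saturation, so no crystals form. The equations are linear in σ, so midnight, which doubles the solubility, doubles p to 14.1 %. Autumn, which doubles the catalyst, shortens τ to 10.7 s and gives 11.0 %. Noon, which doubles the dissolution coefficient, shortens it to 12.8 s and gives 12.2 %. I choose midnight, the highest of these.

The forecast gives 7.1 %, midnight as the best change, and 11 % after autumn, reasoning that “Doubling the solubility doubles the driving force”.

The simulation gives 7.07 %, 11.0 % after autumn, and midnight as the best change, worth 7.1 percentage points. At 30.0 s this flask holds 10.2 % starting material in solution, still made 1.35 times faster than used up, each step taken net. That reading falls at 1.71 settling times, before the plateau is reached. The same flask read at 2.0 min stands at 6.87 settling times, where the exponential has faded and p = κ·a∞·(t − τ) = 46.2 %. That flask holds 46.2 % product.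

The numbers of this flask were chosen freely; the flask was simulated.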